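**Retrosynthetic overview**
- The target is the final deacylation product of its ring-A dipivalate; the seven-membered ring comes from an acid Friedel–Crafts closure of a 4-hydroxystyryl unit onto the only unmasked resorcinol ring of a bis(dihydrofuran) stilbene.
- Each trans-2,3-diaryl-dihydrobenzofuran comes from a phenol and an enantiopure trans-stilbene oxide by Friedel–Crafts epoxide opening, 1,2-aryl (phenonium) shift and oxa-cyclisation; the (2R,3R) ring is made first, the (2S,3S) ring second.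
- All three C6–C2–C6 units derive from one E-stilbene (Heck reaction), used as central phenol (free resorcinol), as the (R,R)-epoxide (bis-pivalate) and as the (S,S)-epoxide (bis-silyl ether).
- The stilbene comes from a 3,5-dioxygenated styrene (C–H borylation/vinylation of resorcinol dipivalate) and a 4-iodophenol silyl ether.
- Ring order: central benzene ring (present from the start), then dihydrofuran A, then dihydrofuran C, then the seven-membered carbocycle.

Abbreviations: TBS = tert-butyldimethylsilyl; Piv = pivaloyl (2,2-dimethylpropanoyl); HFIP = 1,1,1,3,3,3-hexafluoropropan-2-ol; ring A = the 3,5-dioxygenated aryl on the (2R,3R)-dihydrofuran; ring C = the 3,5-dioxygenated aryl on the (2S,3S)-dihydrofuran.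

Assumption: the acid-mediated seven-ring closure gives the relative configuration known for the ε-viniferin → ampelopsin B cyclisation (new benzylic H trans to the H on the neighbouring dihydrofuran C3), which is the S configuration required here.

**Step 1**
Reactants: 1 resorcinol
Product: 2 1,3-phenylene bis(2,2-dimethylpropanoate)
Conditions: PivCl (2.2 equiv), Et3N, DMAP (5 mol%), CH2Cl2, 0 °C → rt
Reagents that add atoms: pivaloyl chloride, CC(C)(C)C(=O)Cl
Why: Standard O-acylation of a phenol; the bulky, electron-withdrawing pivalates steer the next C–H borylation to C-5 and later keep this ring non-nucleophilic.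

**Step 2**
Reactants: 2 1,3-phenylene bis(2,2-dimethylpropanoate); 3 bromoethene (vinyl bromide)
Product: 5 5-ethenyl-1,3-phenylene bis(2,2-dimethylpropanoate), via arylboronate 4 (not isolated)
Conditions: [Ir(OMe)(cod)]2 (1.5 mol%), 4,4'-di-tert-butyl-2,2'-bipyridine (3 mol%), B2pin2 (0.55 equiv), THF, 80 °C; then 3 (1 M in THF, 2 equiv), Pd(dppf)Cl2 (3 mol%), aq. K3PO4, 60 °C
Reagents that add atoms: bis(pinacolato)diboron, CC1(C)OB(OC1(C)C)B1OC(C)(C)C(C)(C)O1 (its boryl group is present in 4 only and is lost again on the way to 5)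
Why: Sterically controlled iridium-catalysed C–H borylation takes the only unflanked C–H (C-5), and the crude boronate undergoes Suzuki–Miyaura vinylation in the same pot.

**Step 3**
Reactants: 6 4-iodophenol
Product: 7 tert-butyl(4-iodophenoxy)dimethylsilane
Conditions: TBSCl (1.1 equiv), imidazole, DMF, rt
Reagents that add atoms: tert-butyldimethylsilyl chloride, CC(C)(C)[Si](C)(C)Cl
Why: Routine imidazole-mediated silylation; the silyl ether keeps the oxygen electron-donating for the later benzylic cation chemistry.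

**Step 4**
Reactants: 5 5-ethenyl-1,3-phenylene bis(2,2-dimethylpropanoate); 7 tert-butyl(4-iodophenoxy)dimethylsilane
Product: 8 5-[(E)-2-(4-TBSO-phenyl)ethenyl]-1,3-phenylene bis(2,2-dimethylpropanoate)
Conditions: Pd(OAc)2 (3 mol%), P(o-tol)3 (6 mol%), Et3N (2 equiv), DMF, 90 °C
Reagents that add atoms: none
Why: Mizoroki–Heck arylation of the styrene; syn-insertion and syn-β-hydride elimination give the E-stilbene, as in established resveratrol syntheses.

**Step 5**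
Reactants: 8 5-[(E)-2-(4-TBSO-phenyl)ethenyl]-1,3-phenylene bis(2,2-dimethylpropanoate)
Product: 9 5-[(E)-2-(4-TBSO-phenyl)ethenyl]benzene-1,3-diol
Conditions: i-Bu2AlH (5 equiv), CH2Cl2, −78 °C; aq. KNaC4H4O6 work-up
Reagents that add atoms: none
Why: Reductive cleavage of the aryl pivalates by the aluminium hydride leaves the aryl silyl ether and the alkene untouched, whereas basic methanolysis would remove the silyl group first.

**Step 6**
Reactants: 9 5-[(E)-2-(4-TBSO-phenyl)ethenyl]benzene-1,3-diol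
Product: 10 (E)-3,5,4'-tris-O-TBS-resveratrol
Conditions: TBSCl (2.4 equiv), imidazole, DMF, rt
Reagents that add atoms: tert-butyldimethylsilyl chloride, CC(C)(C)[Si](C)(C)Cl
Why: Routine silylation; the two bulky silyl ethers shield every nucleophilic position of this ring sterically but can be removed without touching pivalates.

**Step 7**
Reactants: 8 5-[(E)-2-(4-TBSO-phenyl)ethenyl]-1,3-phenylene bis(2,2-dimethylpropanoate)
Product: 11 5-[(2R,3R)-3-(4-TBSO-phenyl)oxiran-2-yl]-1,3-phenylene bis(2,2-dimethylpropanoate)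
Conditions: D-fructose-derived Shi ketone (30 mol%), KHSO5 (as the triple salt 2KHSO5·KHSO4·K2SO4), K2CO3, Bu4NHSO4, MeCN/dimethoxymethane/aq. buffer pH 10.5, 0 °C
Reagents that add atoms: potassium peroxymonosulfate, [K+].[O-]S(=O)(=O)OO
Why: Shi asymmetric epoxidation (chiral dioxirane, spiro transition state) of a trans-stilbene gives the R,R-epoxide, as for trans-stilbene itself, and the basic buffer protects the acid-labile 4-siloxyaryl epoxide.

**Step 8**
Reactants: 10 (E)-3,5,4'-tris-O-TBS-resveratrol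
Product: 12 (2S,3S)-2-[3,5-bis(TBSO)phenyl]-3-(4-TBSO-phenyl)oxirane
Conditions: ent-Shi ketone (L-fructose-derived, 30 mol%), KHSO5 (as the triple salt 2KHSO5·KHSO4·K2SO4), K2CO3, Bu4NHSO4, MeCN/dimethoxymethane/aq. buffer pH 10.5, 0 °C
Reagents that add atoms: potassium peroxymonosulfate, [K+].[O-]S(=O)(=O)OO
Why: The same Shi epoxidation with the enantiomeric ketone delivers the S,S-epoxide needed for the second dihydrofuran.

**Step 9**
Reactants: 9 5-[(E)-2-(4-TBSO-phenyl)ethenyl]benzene-1,3-diol; 11 5-[(2R,3R)-3-(4-TBSO-phenyl)oxiran-2-yl]-1,3-phenylene bis(2,2-dimethylpropanoate)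
Product: 14 5-[(2R,3R)-2-(4-TBSO-phenyl)-4-[(E)-2-(4-TBSO-phenyl)ethenyl]-6-hydroxy-2,3-dihydro-1-benzofuran-3-yl]-1,3-phenylene bis(2,2-dimethylpropanoate), via triaryl carbinol 13 (not isolated)
Conditions: 9 (3 equiv, excess recovered), slow addition of 11, HFIP/CH2Cl2 1:1, −20 → 0 °C; then TsOH·H2O (5 mol%), 0 → 20 °C; Et3N quench
Reagents that add atoms: none
Why: Proposed new method: a migratory dehydrative [3+2] annulation in which HFIP-activated 11 is opened at its 4-siloxybenzylic carbon by C-2 of the resorcinol ring of 9 (para to one OH, ortho to the other, the kinetic site) to give 13; the remaining hydroxyl of 13 sits on the deactivated 3,5-bis(pivaloyloxy)benzylic carbon and can only leave with anti-periplanar participation of the electron-rich ring (phenonium ion, Wagner–Meerwein 1,2-aryl shift with inversion, which fixes C3 as R), and the bridged ion opens to the 4-siloxybenzylic cation that the adjacent phenol traps anti to the C3 aryl (2,3-trans, C2 R); the closest known reactions are fluoroalcohol-promoted Friedel–Crafts opening of aryl epoxides and phenonium-ion 1,2-aryl shifts of β-aryl alcohols.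

**Step 10**
Reactants: 14 (the 2R,3R-dihydrobenzofuran phenol of step 9); 12 (2S,3S)-2-[3,5-bis(TBSO)phenyl]-3-(4-TBSO-phenyl)oxirane
Product: 16 5-[(2R,3R,5S,6S)-5-[3,5-bis(TBSO)phenyl]-2,6-bis(4-TBSO-phenyl)-4-[(E)-2-(4-TBSO-phenyl)ethenyl]-2,3,5,6-tetrahydrobenzo[1,2-b:5,4-b']difuran-3-yl]-1,3-phenylene bis(2,2-dimethylpropanoate), via triaryl carbinol 15 (not isolated)
Conditions: 12 (1.3 equiv, slow addition), HFIP/CH2Cl2 1:1, −20 → 0 °C; then TsOH·H2O (5 mol%), 0 → 20 °C; Et3N quench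
Reagents that add atoms: none
Why: Proposed new method: the same Friedel–Crafts opening/1,2-aryl shift/oxa-cyclisation cascade as in step 9, now at C-5 of 14 (ortho to the free OH, para to the ring oxygen); the carbinol carbon of 15 is again substituted with inversion by the migrating benzofuran ring (C5 S) and the phenol closes trans (C6 S), while ring A (pivalates, electronic) and ring C (silyl ethers, steric) stay out of the Friedel–Crafts chemistry; closest known reactions as in step 9.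

**Step 11**
Reactants: 16 (the 2R,3R,5S,6S-bis(dihydrofuran) stilbene of step 10)
Product: 18 ring-A dipivalate of the cyclised trimer (all five stereocentres as in the target), via pentaphenol 17 (not isolated)
Conditions: KHF2 (6 equiv), MeOH/THF, rt; then HCl (to 0.5 M in MeOH), 40 °C
Reagents that add atoms: none
Why: KHF2 cleaves the five aryl silyl ethers but not the pivalates; acid then protonates the 4-hydroxystilbene to its benzylic (p-quinone-methide-type) cation, and only the freed ring C can close the seven-membered ring by Friedel–Crafts alkylation (ring A is deactivated), setting the new centre (S) under substrate control as in the known ε-viniferin → ampelopsin B cyclisation.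

**Step 12**
Reactants: 18 ring-A dipivalate of the cyclised trimer
Product: 19 target CNP0136963.1
Conditions: K2CO3, degassed MeOH, 30 °C, argon; dilute acid work-up
Reagents that add atoms: none
Why: Base-catalysed transesterification removes the two aryl pivalates without touching any stereocentre (no epimerisable position under mild base; air excluded to protect the polyphenol).

**Compound list**
1 | resorcinol (benzene-1,3-diol) | Oc1cccc(O)c1 | starting material
2 | 1,3-phenylene bis(2,2-dimethylpropanoate) | CC(C)(C)C(=O)Oc1cccc(OC(=O)C(C)(C)C)c1 | intermediate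
3 | bromoethene (vinyl bromide) | C=CBr | starting material
4 | 5-(4,4,5,5-tetramethyl-1,3,2-dioxaborolan-2-yl)-1,3-phenylene bis(2,2-dimethylpropanoate) | CC(C)(C)C(=O)Oc1cc(OC(=O)C(C)(C)C)cc(c1)B1OC(C)(C)C(C)(C)O1 | intermediate
5 | 5-ethenyl-1,3-phenylene bis(2,2-dimethylpropanoate) | C=Cc1cc(OC(=O)C(C)(C)C)cc(OC(=O)C(C)(C)C)c1 | intermediate
6 | 4-iodophenol | Oc1ccc(I)cc1 | starting material
7 | tert-butyl(4-iodophenoxy)dimethylsilane | CC(C)(C)[Si](C)(C)Oc1ccc(I)cc1 | intermediate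
8 | 5-[(E)-2-{4-[(tert-butyldimethylsilyl)oxy]phenyl}ethenyl]-1,3-phenylene bis(2,2-dimethylpropanoate) | CC(C)(C)C(=O)Oc1cc(/C=C/c2ccc(O[Si](C)(C)C(C)(C)C)cc2)cc(OC(=O)C(C)(C)C)c1 | intermediate
9 | 5-[(E)-2-{4-[(tert-butyldimethylsilyl)oxy]phenyl}ethenyl]benzene-1,3-diol | Oc1cc(O)cc(/C=C/c2ccc(O[Si](C)(C)C(C)(C)C)cc2)c1 | intermediate
10 | (E)-3,5,4'-tris-O-(tert-butyldimethylsilyl)resveratrol | CC(C)(C)[Si](C)(C)Oc1ccc(/C=C/c2cc(O[Si](C)(C)C(C)(C)C)cc(O[Si](C)(C)C(C)(C)C)c2)cc1 | intermediate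
11 | 5-[(2R,3R)-3-{4-[(tert-butyldimethylsilyl)oxy]phenyl}oxiran-2-yl]-1,3-phenylene bis(2,2-dimethylpropanoate) | CC(C)(C)C(=O)Oc1cc(OC(=O)C(C)(C)C)cc(c1)[C@@H]2[C@H](O2)c3ccc(O[Si](C)(C)C(C)(C)C)cc3 | intermediate
12 | (2S,3S)-2-{3,5-bis[(tert-butyldimethylsilyl)oxy]phenyl}-3-{4-[(tert-butyldimethylsilyl)oxy]phenyl}oxirane | CC(C)(C)[Si](C)(C)Oc1cc(O[Si](C)(C)C(C)(C)C)cc(c1)[C@H]2[C@@H](O2)c3ccc(O[Si](C)(C)C(C)(C)C)cc3 | intermediate
13 | 5-[(1S,2R)-2-{2,4-dihydroxy-6-[(E)-2-(4-TBSO-phenyl)ethenyl]phenyl}-1-hydroxy-2-(4-TBSO-phenyl)ethyl]-1,3-phenylene bis(2,2-dimethylpropanoate) (C-2 from inversion at the epoxide carbon; this centre is erased later) | CC(C)(C)C(=O)Oc1cc(OC(=O)C(C)(C)C)cc(c1)[C@@H](O)[C@H](c2ccc(O[Si](C)(C)C(C)(C)C)cc2)c3c(O)cc(O)cc3/C=C/c4ccc(O[Si](C)(C)C(C)(C)C)cc4 | intermediate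
14 | 5-[(2R,3R)-2-(4-TBSO-phenyl)-4-[(E)-2-(4-TBSO-phenyl)ethenyl]-6-hydroxy-2,3-dihydro-1-benzofuran-3-yl]-1,3-phenylene bis(2,2-dimethylpropanoate) | Oc1cc2O[C@@H](c3ccc(O[Si](C)(C)C(C)(C)C)cc3)[C@H](c3cc(OC(=O)C(C)(C)C)cc(OC(=O)C(C)(C)C)c3)c2c(/C=C/c2ccc(O[Si](C)(C)C(C)(C)C)cc2)c1 | intermediate
15 | 5-[(2R,3R)-5-[(1S,2R)-2-[3,5-bis(TBSO)phenyl]-2-hydroxy-1-(4-TBSO-phenyl)ethyl]-2-(4-TBSO-phenyl)-4-[(E)-2-(4-TBSO-phenyl)ethenyl]-6-hydroxy-2,3-dihydro-1-benzofuran-3-yl]-1,3-phenylene bis(2,2-dimethylpropanoate) | Oc1cc2O[C@@H](c3ccc(O[Si](C)(C)C(C)(C)C)cc3)[C@H](c3cc(OC(=O)C(C)(C)C)cc(OC(=O)C(C)(C)C)c3)c2c(/C=C/c2ccc(O[Si](C)(C)C(C)(C)C)cc2)c1[C@H](c1ccc(O[Si](C)(C)C(C)(C)C)cc1)[C@@H](O)c1cc(O[Si](C)(C)C(C)(C)C)cc(O[Si](C)(C)C(C)(C)C)c1 | intermediate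
16 | 5-[(2R,3R,5S,6S)-5-[3,5-bis(TBSO)phenyl]-2,6-bis(4-TBSO-phenyl)-4-[(E)-2-(4-TBSO-phenyl)ethenyl]-2,3,5,6-tetrahydrobenzo[1,2-b:5,4-b']difuran-3-yl]-1,3-phenylene bis(2,2-dimethylpropanoate) | c1c2O[C@@H](c3ccc(O[Si](C)(C)C(C)(C)C)cc3)[C@H](c3cc(OC(=O)C(C)(C)C)cc(OC(=O)C(C)(C)C)c3)c2c(/C=C/c2ccc(O[Si](C)(C)C(C)(C)C)cc2)c2c1O[C@H](c1ccc(O[Si](C)(C)C(C)(C)C)cc1)[C@H]2c1cc(O[Si](C)(C)C(C)(C)C)cc(O[Si](C)(C)C(C)(C)C)c1 | intermediate
17 | 5-[(2R,3R,5S,6S)-5-(3,5-dihydroxyphenyl)-2,6-bis(4-hydroxyphenyl)-4-[(E)-2-(4-hydroxyphenyl)ethenyl]-2,3,5,6-tetrahydrobenzo[1,2-b:5,4-b']difuran-3-yl]-1,3-phenylene bis(2,2-dimethylpropanoate) | c1c2O[C@@H](c3ccc(O)cc3)[C@H](c3cc(OC(=O)C(C)(C)C)cc(OC(=O)C(C)(C)C)c3)c2c(/C=C/c2ccc(O)cc2)c2c1O[C@H](c1ccc(O)cc1)[C@H]2c1cc(O)cc(O)c1 | intermediate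
18 | ring-A dipivalate of the target: the cyclised trimer whose 3,5-dioxygenated ring on the (2R,3R)-dihydrofuran carries two pivalates, all other phenols free | Oc1ccc([C@@H]2Cc3c4c(cc5c3[C@@H](c3cc(OC(=O)C(C)(C)C)cc(OC(=O)C(C)(C)C)c3)[C@H](c3ccc(O)cc3)O5)O[C@H](c3ccc(O)cc3)[C@H]4c3cc(O)cc(O)c32)cc1 | intermediate
19 | target CNP0136963.1: central benzene ring fused to (a) a (2R,3R)-2-(4-hydroxyphenyl)-3-(3,5-dihydroxyphenyl)-2,3-dihydrofuran and (b) a (2S,3S)-2-(4-hydroxyphenyl)-2,3-dihydrofuran whose C3 resorcinol ring is tied back through its ortho carbon to an (S)-CH(4-hydroxyphenyl)–CH2 bridge on the central ring (seven-membered carbocycle) | Oc1ccc([C@@H]2Cc3c4c(cc5c3[C@@H](c3cc(O)cc(O)c3)[C@H](c3ccc(O)cc3)O5)O[C@H](c3ccc(O)cc3)[C@H]4c3cc(O)cc(O)c32)cc1 | target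

**Step count**
Total steps: 12. Longest linear sequence: 9 steps (1, 2, 4, 5, 6, 8, 10, 11, 12).

**Three steps most likely to fail**

Step 9 (the proposed new annulation). It can fail in four ways. Epoxide 11 may isomerise in HFIP (Meinwald) before it is trapped. The phenol oxygen may displace the carbinol directly and give the regioisomeric 3-(4-siloxyphenyl) dihydrofuran. Alkylation may occur between the two hydroxyls instead of next to the styryl group. The acid may attack the electron-rich stilbene or re-open the product.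
The fallback uses known reactions only; it sets out from 5 and 9 and comes back at 14. Jacobsen epoxidation of 5 with the (salen)MnCl enantiomer that gives the R product (mCPBA, N-methylmorpholine N-oxide, −78 °C) gives 5-[(2R)-oxiran-2-yl]-1,3-phenylene bis(2,2-dimethylpropanoate) F1. HFIP-promoted Friedel–Crafts opening of F1 by excess 9 at the benzylic carbon, with inversion, gives the 2,2-diarylethanol 5-[(1R)-1-{2,4-dihydroxy-6-[(E)-2-(4-TBSO-phenyl)ethenyl]phenyl}-2-hydroxyethyl]-1,3-phenylene bis(2,2-dimethylpropanoate) F2. Oxidation of the primary alcohol (SO3·pyridine, DMSO, i-Pr2NEt) gives the aldehyde, isolated as its lactol 5-[(3R)-2,6-dihydroxy-4-[(E)-2-(4-TBSO-phenyl)ethenyl]-2,3-dihydro-1-benzofuran-3-yl]-1,3-phenylene bis(2,2-dimethylpropanoate) F3. Iodine–magnesium exchange on 7 (i-PrMgCl·LiCl) gives 4-[(tert-butyldimethylsilyl)oxy]phenylmagnesium chloride F4, which adds to F3 at −40 °C to give the carbinol 5-[(1R)-1-{2,4-dihydroxy-6-[(E)-2-(4-TBSO-phenyl)ethenyl]phenyl}-2-hydroxy-2-(4-TBSO-phenyl)ethyl]-1,3-phenylene bis(2,2-dimethylpropanoate) F5 as a mixture of carbinol epimers. Pyridinium tosylate in CH2Cl2 then ionises the 4-siloxybenzylic alcohol and the phenol closes to the trans-dihydrobenzofuran 14, the carbinol-to-dihydrofuran closure established in resveratrol-oligomer synthesis.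

Step 10 (the same new annulation on a more hindered phenol). The nucleophilic carbon of 14 is flanked by the styryl group, attack at C-7 between the two oxygens is possible, and the silyl ethers of 12 are less robust to acid.
The fallback is again known chemistry; it sets out from 10 and 14 and comes back at 16. Ozonolysis of 10 (O3, CH2Cl2/MeOH, −78 °C; Me2S) gives 3,5-bis[(tert-butyldimethylsilyl)oxy]benzaldehyde F6. Wittig methylenation (Ph3PCH3Br, KOt-Bu) gives [(5-ethenyl-1,3-phenylene)bis(oxy)]bis(tert-butyldimethylsilane) F7. Jacobsen epoxidation with the other (salen)MnCl enantiomer gives (2S)-2-{3,5-bis[(tert-butyldimethylsilyl)oxy]phenyl}oxirane F8. HFIP-promoted opening of F8 by 14 at C-5, with inversion, gives the primary alcohol 5-[(2R,3R)-5-[(1S)-1-[3,5-bis(TBSO)phenyl]-2-hydroxyethyl]-2-(4-TBSO-phenyl)-4-[(E)-2-(4-TBSO-phenyl)ethenyl]-6-hydroxy-2,3-dihydro-1-benzofuran-3-yl]-1,3-phenylene bis(2,2-dimethylpropanoate) F9. Oxidation as before gives the lactol 5-[(2R,3R,5S)-5-[3,5-bis(TBSO)phenyl]-6-hydroxy-2-(4-TBSO-phenyl)-4-[(E)-2-(4-TBSO-phenyl)ethenyl]-2,3,5,6-tetrahydrobenzo[1,2-b:5,4-b']difuran-3-yl]-1,3-phenylene bis(2,2-dimethylpropanoate) F10. Addition of the same Grignard reagent F4 gives the carbinol 5-[(2R,3R)-5-[(1S)-1-[3,5-bis(TBSO)phenyl]-2-hydroxy-2-(4-TBSO-phenyl)ethyl]-2-(4-TBSO-phenyl)-4-[(E)-2-(4-TBSO-phenyl)ethenyl]-6-hydroxy-2,3-dihydro-1-benzofuran-3-yl]-1,3-phenylene bis(2,2-dimethylpropanoate) F11, and pyridinium tosylate closes it to 16.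

Step 11 (desilylation and seven-ring closure). Partial loss of the pivalates would let ring A compete and erode the single-enantiomer outcome. Acid can also open a dihydrofuran at its 4-hydroxybenzylic carbon, and the resulting cation can add to the stilbene (ampelopsin D-type indane). The wrong epimer at the new centre is a further possibility.
The fallback replaces protecting-group control by catalyst control; it sets out from 16 and comes back at 19. KHF2 in MeOH followed by K2CO3 in MeOH removes all silyl and pivaloyl groups and gives the meso nonaphenol 5,5'-[(2R,3R,5S,6S)-2,6-bis(4-hydroxyphenyl)-4-[(E)-2-(4-hydroxyphenyl)ethenyl]-2,3,5,6-tetrahydrobenzo[1,2-b:5,4-b']difuran-3,5-diyl]bis(benzene-1,3-diol) F12. A chiral BINOL-derived phosphoric acid, for example TRIP (enantiomer as required, chosen by screening), then catalyses the cyclisation of the quinone-methide-type cation onto one of the two enantiotopic resorcinol rings and gives 19 directly.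

**Further compounds**
F1 | step 9 | 5-[(2R)-oxiran-2-yl]-1,3-phenylene bis(2,2-dimethylpropanoate) | CC(C)(C)C(=O)Oc1cc(OC(=O)C(C)(C)C)cc(c1)[C@@H]1CO1
F2 | step 9 | 5-[(1R)-1-{2,4-dihydroxy-6-[(E)-2-(4-TBSO-phenyl)ethenyl]phenyl}-2-hydroxyethyl]-1,3-phenylene bis(2,2-dimethylpropanoate) | OC[C@H](c1cc(OC(=O)C(C)(C)C)cc(OC(=O)C(C)(C)C)c1)c1c(O)cc(O)cc1/C=C/c1ccc(O[Si](C)(C)C(C)(C)C)cc1
F3 | step 9 | 5-[(3R)-2,6-dihydroxy-4-[(E)-2-(4-TBSO-phenyl)ethenyl]-2,3-dihydro-1-benzofuran-3-yl]-1,3-phenylene bis(2,2-dimethylpropanoate) (lactol, both C-2 epimers) | OC1Oc2cc(O)cc(/C=C/c3ccc(O[Si](C)(C)C(C)(C)C)cc3)c2[C@H]1c1cc(OC(=O)C(C)(C)C)cc(OC(=O)C(C)(C)C)c1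
F4 | step 9 | 4-[(tert-butyldimethylsilyl)oxy]phenylmagnesium chloride | CC(C)(C)[Si](C)(C)Oc1ccc([Mg]Cl)cc1
F5 | step 9 | 5-[(1R)-1-{2,4-dihydroxy-6-[(E)-2-(4-TBSO-phenyl)ethenyl]phenyl}-2-hydroxy-2-(4-TBSO-phenyl)ethyl]-1,3-phenylene bis(2,2-dimethylpropanoate) (both carbinol epimers) | OC(c1ccc(O[Si](C)(C)C(C)(C)C)cc1)[C@H](c1cc(OC(=O)C(C)(C)C)cc(OC(=O)C(C)(C)C)c1)c1c(O)cc(O)cc1/C=C/c1ccc(O[Si](C)(C)C(C)(C)C)cc1
F6 | step 10 | 3,5-bis[(tert-butyldimethylsilyl)oxy]benzaldehyde | O=Cc1cc(O[Si](C)(C)C(C)(C)C)cc(O[Si](C)(C)C(C)(C)C)c1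
F7 | step 10 | [(5-ethenyl-1,3-phenylene)bis(oxy)]bis(tert-butyldimethylsilane) | C=Cc1cc(O[Si](C)(C)C(C)(C)C)cc(O[Si](C)(C)C(C)(C)C)c1
F8 | step 10 | (2S)-2-{3,5-bis[(tert-butyldimethylsilyl)oxy]phenyl}oxirane | CC(C)(C)[Si](C)(C)Oc1cc(O[Si](C)(C)C(C)(C)C)cc(c1)[C@H]1CO1
F9 | step 10 | 5-[(2R,3R)-5-[(1S)-1-[3,5-bis(TBSO)phenyl]-2-hydroxyethyl]-2-(4-TBSO-phenyl)-4-[(E)-2-(4-TBSO-phenyl)ethenyl]-6-hydroxy-2,3-dihydro-1-benzofuran-3-yl]-1,3-phenylene bis(2,2-dimethylpropanoate) | Oc1cc2O[C@@H](c3ccc(O[Si](C)(C)C(C)(C)C)cc3)[C@H](c3cc(OC(=O)C(C)(C)C)cc(OC(=O)C(C)(C)C)c3)c2c(/C=C/c2ccc(O[Si](C)(C)C(C)(C)C)cc2)c1[C@@H](CO)c1cc(O[Si](C)(C)C(C)(C)C)cc(O[Si](C)(C)C(C)(C)C)c1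
F10 | step 10 | 5-[(2R,3R,5S)-5-[3,5-bis(TBSO)phenyl]-6-hydroxy-2-(4-TBSO-phenyl)-4-[(E)-2-(4-TBSO-phenyl)ethenyl]-2,3,5,6-tetrahydrobenzo[1,2-b:5,4-b']difuran-3-yl]-1,3-phenylene bis(2,2-dimethylpropanoate) (lactol, both C-6 epimers) | c1c2O[C@@H](c3ccc(O[Si](C)(C)C(C)(C)C)cc3)[C@H](c3cc(OC(=O)C(C)(C)C)cc(OC(=O)C(C)(C)C)c3)c2c(/C=C/c2ccc(O[Si](C)(C)C(C)(C)C)cc2)c2c1OC(O)[C@H]2c1cc(O[Si](C)(C)C(C)(C)C)cc(O[Si](C)(C)C(C)(C)C)c1
F11 | step 10 | 5-[(2R,3R)-5-[(1S)-1-[3,5-bis(TBSO)phenyl]-2-hydroxy-2-(4-TBSO-phenyl)ethyl]-2-(4-TBSO-phenyl)-4-[(E)-2-(4-TBSO-phenyl)ethenyl]-6-hydroxy-2,3-dihydro-1-benzofuran-3-yl]-1,3-phenylene bis(2,2-dimethylpropanoate) (both carbinol epimers) | Oc1cc2O[C@@H](c3ccc(O[Si](C)(C)C(C)(C)C)cc3)[C@H](c3cc(OC(=O)C(C)(C)C)cc(OC(=O)C(C)(C)C)c3)c2c(/C=C/c2ccc(O[Si](C)(C)C(C)(C)C)cc2)c1[C@@H](C(O)c1ccc(O[Si](C)(C)C(C)(C)C)cc1)c1cc(O[Si](C)(C)C(C)(C)C)cc(O[Si](C)(C)C(C)(C)C)c1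
F12 | step 11 | 5,5'-[(2R,3R,5S,6S)-2,6-bis(4-hydroxyphenyl)-4-[(E)-2-(4-hydroxyphenyl)ethenyl]-2,3,5,6-tetrahydrobenzo[1,2-b:5,4-b']difuran-3,5-diyl]bis(benzene-1,3-diol) (meso) | c1c2O[C@@H](c3ccc(O)cc3)[C@H](c3cc(O)cc(O)c3)c2c(/C=C/c2ccc(O)cc2)c2c1O[C@H](c1ccc(O)cc1)[C@H]2c1cc(O)cc(O)c1
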